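(The earlier runs and the new flask are calculated on assumed constants, noise included.)

Sunday's run, poor in D, shows dissolved Z levelling near 12.0% of the charge. Friday's, richer in D, reads on average 5.75% over its last readings, which fall as they go, scatter included.

| setting | Sunday's | Friday's | flask |
|---|---|---|---|
| X | 20 mM | 20 mM | 20 mM |
| D | 9 mM | 36 mM | 18.0 mM |
| remark | run made earlier | run made earlier |  |
| time |  |  | 1.0 h |

| run | time / min | G / % | Z / % |
|---|---|---|---|
| Sunday's | 6.00 | 4 | 5 |
| Sunday's | 15.0 | 4 | 8 |
| Sunday's | 20.0 | 5 | 9 |
| Sunday's | 30.0 | 5 | 11 |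
| Sunday's | 40.0 | 8 | 11 |
| Sunday's | 50.0 | 9 | 12 |
| Friday's | 6.00 | 1 | 4 |
| Friday's | 15.0 | 8 | 5 |
| Friday's | 20.0 | 10 | 8 |
| Friday's | 30.0 | 15 | 8 |
| Friday's | 40.0 | 24 | 5 |
| Friday's | 50.0 | 29 | 2 |

(standard deviation of a reading: 1.5 percentage points)

- solid, in amounts per volume of the solution: X
- at the start none of X is in solution
- Z is what X becomes in solution
- Z means what is dissolved; the solid is not counted in it

- the G standing at 1.0 h, as a percentage of the X charged
- concentration of Z in solution at 1.0 h, in percent of saturation

We let X dissolve at κ(S−Z), with S the saturation as a fraction of the charge, and let D take Z at κaDZ, pseudo-first-order in Z while D is held. In this picture Z levels at S divided by the sum of one and aD, and the two runs, as readings with their scatter, give a = 0.0631 mM⁻¹ and S = 18.8%. For our flask that makes 8.81%, the standing fraction, the Z at which dissolving equals use.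

Friday's late climb in G, 0.00633 min⁻¹, gives κ = 0.0485 min⁻¹. So G forms at g = 0.00485 min⁻¹ at the standing fraction, and integrating the rise of Z costs a lag of 9.66 min.

With D held at its charge we get the upper edge of our estimate, G 24.4%, with Z at 46.8% of saturation. Holding D throughout at the 72.9% of its charge which that G leaves gives the lower edge: Z 10.3%, which is 54.7% of saturation, and G 20.1%.

The forecast, where “G appears autocatalytic”, says G 15%, less than our lower edge, and Z at 62% of saturation, more than our highest figure for it.

The flask gives G 23.2% and Z at 52.2% of saturation, inside both of our ranges.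

    D → E (k = 3.20 × 10⁻⁶ s⁻¹)
    X ⇌ Z, rate k2*(cs2 - [Z]) while solid is left; crystals form when [Z] > cs2 (solubility = 3.60 mM, k = 0.00100 s⁻¹)
    Z + D → G (k = 0.0590 M⁻¹ s⁻¹)
    Z + G → Q (k = 0.0290 M⁻¹ s⁻¹)

A neighbouring flask with the same charges is read at 40 min. The same standing fraction, rate and lag, with D at its charge, put G at 14.7%. This neighbour holds Z 9.03%, close to the standing fraction, and more G than that figure, at 15.5%.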